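**Retrosynthetic overview**

1. The strategy rests on the maleimide ring N1–C2(=O)–C3=C4–C5(=O), where C3 carries the 1-methylimidazol-5-yl ring and C4 the 6-bromoindol-3-yl ring. The C3=C4 unit with its two heteroaryl groups is a diheteroaryl alkyne, C2(=O)–N1 is an isocyanate and C5(=O) is carbon monoxide (the mirror assignment gives the same product).
2. Key disconnection: the C3–C2, C4–C5 and N1–C5 bonds are broken together, giving alkyne 5, benzyl isocyanate and CO, joined by a Ru3(CO)12-catalysed [2+2+1] cocyclisation.
3. Alkyne 5 comes from a Sonogashira coupling at the C3–I bond of 6-bromo-3-iodo-1-tosylindole with 5-ethynyl-1-methylimidazole; the iodide comes from 6-bromoindole.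
4. End game: KOH converts the N-benzyl imide to the cyclic anhydride and removes the tosyl group in the same pot; NH4OAc then gives the N–H imide.
5. Ring order: the indole and imidazole rings are bought; the maleimide ring is the only ring built (step 4), and its nitrogen substituent is then exchanged (steps 5 and 6).

Key step: step 4

Remark: 6-bromoindole, 5-ethynyl-1-methylimidazole, benzyl isocyanate and carbon monoxide are taken as purchased materials; iodide 2 is light-sensitive and should be tosylated on the day it is made.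

**Route**

Step 1
Reactants: 1 6-bromo-1H-indole
Product: 2 6-bromo-3-iodo-1H-indole
Conditions: I2, KOH, DMF, rt; aq NaHSO3 quench, filtration
Reagents that add atoms: iodine, II
Why: Electrophilic aromatic iodination by I2/KOH takes place at C3, the most nucleophilic position of the indole, and leaves the C6–Br bond untouched.

Step 2
Reactants: 2 6-bromo-3-iodo-1H-indole
Product: 3 6-bromo-3-iodo-1-(4-methylphenylsulfonyl)-1H-indole
Conditions: TsCl, 50% aq NaOH, Bu4NHSO4 (cat.), toluene, rt
Reagents that add atoms: p-toluenesulfonyl chloride, Cc1ccc(S(=O)(=O)Cl)cc1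
Why: Phase-transfer N-sulfonylation occurs at the indole nitrogen only, and the electron-withdrawing tosyl group stabilises the labile 3-iodoindole and masks the N–H for steps 3 and 4.

Step 3
Reactants: 3 6-bromo-3-iodo-1-(4-methylphenylsulfonyl)-1H-indole; 4 5-ethynyl-1-methyl-1H-imidazole
Product: 5 6-bromo-3-[(1-methyl-1H-imidazol-5-yl)ethynyl]-1-(4-methylphenylsulfonyl)-1H-indole
Conditions: PdCl2(PPh3)2 (3 mol%), CuI (5 mol%), Et3N, THF, rt, argon
Reagents that add atoms: none
Why: Sonogashira coupling, in which oxidative addition at room temperature is much faster at the C3–I bond than at the C6–Br bond, so the copper acetylide of 4 is joined at C3 only.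

Step 4
Reactants: 5 6-bromo-3-[(1-methyl-1H-imidazol-5-yl)ethynyl]-1-(4-methylphenylsulfonyl)-1H-indole; 6 benzyl isocyanate; 7 carbon monoxide
Product: 8 1-benzyl-3-[6-bromo-1-(4-methylphenylsulfonyl)-1H-indol-3-yl]-4-(1-methyl-1H-imidazol-5-yl)-1H-pyrrole-2,5-dione
Conditions: Ru3(CO)12 (5 mol%), CO (1 atm), BnNCO (2 equiv, slow addition), mesitylene, 130 °C
Reagents that add atoms: none
Why: Zerovalent ruthenium from Ru3(CO)12 couples the alkyne of 5 with the C=N bond of the isocyanate by oxidative cyclisation to a five-membered azaruthenacycle (Ru–N and Ru–vinyl bonds), which forms the first alkene-carbon to carbonyl-carbon bond; CO then inserts into the Ru–vinyl bond to form the second, and C–N reductive elimination from the six-membered acyl amido ruthenacycle closes the imide and releases the catalyst. The closest known reaction type is the Ru3(CO)12-catalysed [2+2+1] cocyclisation of internal diaryl alkynes, isocyanates and CO to polysubstituted maleimides in mesitylene at 130 °C under 1 atm CO. The maleimide ring, the only ring formed, therefore closes by reductive elimination at the metal as a formal [2+2+1] cycloaddition, and no stereocentre is created. Regioselectivity is not needed, because both alkyne carbons end bonded to a carbonyl carbon of the imide; the step needs chemoselectivity over alkyne/alkyne/CO cyclisation, alkyne cyclotrimerisation and isocyanate cyclotrimerisation, which the two bulky heteroaryl groups on the alkyne, the CO atmosphere and the slow addition of excess isocyanate should secure. The N-tosyl group removes the indole N–H that would add to the isocyanate, the C6–Br bond should not undergo oxidative addition to ruthenium carbonyl species under CO, and the imidazole N3 is expected to bind ruthenium only reversibly at 130 °C, as nitrogen heteroarenes do in other Ru3(CO)12 carbonylations.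

Step 5
Reactants: 8 1-benzyl-3-[6-bromo-1-(4-methylphenylsulfonyl)-1H-indol-3-yl]-4-(1-methyl-1H-imidazol-5-yl)-1H-pyrrole-2,5-dione
Product: 10 3-(6-bromo-1H-indol-3-yl)-4-(1-methyl-1H-imidazol-5-yl)furan-2,5-dione, via dipotassium diarylmaleate 9 (not isolated)
Conditions: 5 M aq KOH, EtOH, reflux; then aq HCl (pH 1), then adjusted to pH 5 for extraction
Reagents that add atoms: potassium hydroxide, [K+].[OH-]
Why: Hydroxide opens the N-benzyl imide by acyl substitution (imide hydrolysis) and cleaves the indole sulfonamide in the same pot, and on acidification the cis-diacid from 9 cyclodehydrates spontaneously to the five-membered anhydride, as 2,3-diaryl maleic acids do.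

Step 6
Reactants: 10 3-(6-bromo-1H-indol-3-yl)-4-(1-methyl-1H-imidazol-5-yl)furan-2,5-dione
Product: 11 didemnimide D, 3-(6-bromo-1H-indol-3-yl)-4-(1-methyl-1H-imidazol-5-yl)-1H-pyrrole-2,5-dione
Conditions: NH4OAc (excess, melt), 140 °C
Reagents that add atoms: ammonium acetate, CC(=O)[O-].[NH4+]
Why: Anhydride-to-imide exchange, in which ammonia from the NH4OAc melt acylates at a ring carbonyl and the melt temperature drives cyclodehydration to the N-unsubstituted maleimide, with the aryl bromide, indole and imidazole untouched.

**Compound list**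

1 | 6-bromo-1H-indole | Brc1ccc2cc[nH]c2c1 | starting material
2 | 6-bromo-3-iodo-1H-indole | Brc1ccc2c(I)c[nH]c2c1 | intermediate
3 | 6-bromo-3-iodo-1-(4-methylphenylsulfonyl)-1H-indole | Cc1ccc(S(=O)(=O)n2cc(I)c3ccc(Br)cc32)cc1 | intermediate
4 | 5-ethynyl-1-methyl-1H-imidazole | C#Cc1cncn1C | starting material
5 | 6-bromo-3-[(1-methyl-1H-imidazol-5-yl)ethynyl]-1-(4-methylphenylsulfonyl)-1H-indole | Cn1cncc1C#Cc1cn(S(=O)(=O)c2ccc(C)cc2)c2cc(Br)ccc12 | intermediate
6 | benzyl isocyanate | O=C=NCc1ccccc1 | starting material
7 | carbon monoxide | [C-]#[O+] | starting material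
8 | 1-benzyl-3-[6-bromo-1-(4-methylphenylsulfonyl)-1H-indol-3-yl]-4-(1-methyl-1H-imidazol-5-yl)-1H-pyrrole-2,5-dione | Cn1cncc1C1=C(c2cn(S(=O)(=O)c3ccc(C)cc3)c3cc(Br)ccc23)C(=O)N(Cc2ccccc2)C1=O | intermediate
9 | dipotassium (Z)-2-(6-bromo-1H-indol-3-yl)-3-(1-methyl-1H-imidazol-5-yl)but-2-enedioate | Cn1cncc1/C(C(=O)[O-])=C(/C(=O)[O-])c1c[nH]c2cc(Br)ccc12.[K+].[K+] | intermediate
10 | 3-(6-bromo-1H-indol-3-yl)-4-(1-methyl-1H-imidazol-5-yl)furan-2,5-dione | Cn1cncc1C1=C(c2c[nH]c3cc(Br)ccc23)C(=O)OC1=O | intermediate
11 | didemnimide D, 3-(6-bromo-1H-indol-3-yl)-4-(1-methyl-1H-imidazol-5-yl)-1H-pyrrole-2,5-dione | Cn1cncc1C1=C(c2c[nH]c3cc(Br)ccc23)C(=O)NC1=O | target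

**Step count**

Total steps: 6. Longest linear sequence: 6 steps (from 6-bromoindole 1).

**Steps most likely to fail**

1. Step 4. The imidazole N3 may hold the ruthenium carbonyl species out of the catalytic cycle, and it may also promote cyclotrimerisation of the isocyanate, so that the cocyclisation is starved and alkyne/alkyne/CO cyclisation takes over. The fallback builds the maleimide from a preformed imide ring; it sets out from 1 and returns at 8. Compound 1 is treated with EtMgBr in THF/toluene to give (6-bromo-1H-indol-1-yl)magnesium bromide F1. F1 attacks 1-benzyl-3,4-dibromo-1H-pyrrole-2,5-dione through C3 of the indole and expels bromide to give 1-benzyl-3-bromo-4-(6-bromo-1H-indol-3-yl)-1H-pyrrole-2,5-dione F2. N-Tosylation (TsCl, Et3N, DMAP, CH2Cl2) gives 1-benzyl-3-bromo-4-[6-bromo-1-(4-methylphenylsulfonyl)-1H-indol-3-yl]-1H-pyrrole-2,5-dione F3. Stille coupling of F3 with 1-methyl-5-(tributylstannyl)imidazole (Pd(PPh3)4, CuI, DMF, 80 °C) should take place at the activated vinyl C–Br bond in preference to the aryl C–Br bond and give 8.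

2. Step 3. CuI-mediated oxidative dimerisation of the electron-rich heteroaryl alkyne, and binding of copper by the imidazole that slows transmetalation, could force heating and so erode the iodide-over-bromide selectivity. The fallback is a copper-free Negishi alkynylation; it sets out from 4 and returns at 5. Alkyne 4 is converted with ZnBr2 and Et3N in THF to [(1-methyl-1H-imidazol-5-yl)ethynyl]zinc bromide F4, which is coupled with iodide 3 (Pd(PPh3)4, THF, rt) at the C–I bond to give 5.

3. Step 5. Hydrolysis of the hindered imide may stop short of complete ring opening, and the amphoteric imidazolyl anhydride may be lost to the aqueous phase or re-opened during the pH adjustment. The fallback avoids the anhydride by using an acid-labile nitrogen substituent; it sets out from 5 and returns at 11. Alkyne 5 is cocyclised with 2,4-dimethoxybenzyl isocyanate and CO under the conditions of step 4 to give 3-[6-bromo-1-(4-methylphenylsulfonyl)-1H-indol-3-yl]-1-(2,4-dimethoxybenzyl)-4-(1-methyl-1H-imidazol-5-yl)-1H-pyrrole-2,5-dione F5. TFA/anisole at 80 °C removes the dimethoxybenzyl group to give 3-[6-bromo-1-(4-methylphenylsulfonyl)-1H-indol-3-yl]-4-(1-methyl-1H-imidazol-5-yl)-1H-pyrrole-2,5-dione F6. Tetrabutylammonium fluoride in THF at reflux cleaves the indole sulfonamide to give 11.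

**Further compounds**

F1 | step 4 | (6-bromo-1H-indol-1-yl)magnesium bromide | Br[Mg]n1ccc2ccc(Br)cc21
F2 | step 4 | 1-benzyl-3-bromo-4-(6-bromo-1H-indol-3-yl)-1H-pyrrole-2,5-dione | O=C1C(Br)=C(c2c[nH]c3cc(Br)ccc23)C(=O)N1Cc1ccccc1
F3 | step 4 | 1-benzyl-3-bromo-4-[6-bromo-1-(4-methylphenylsulfonyl)-1H-indol-3-yl]-1H-pyrrole-2,5-dione | Cc1ccc(S(=O)(=O)n2cc(C3=C(Br)C(=O)N(Cc4ccccc4)C3=O)c3ccc(Br)cc32)cc1
F4 | step 3 | [(1-methyl-1H-imidazol-5-yl)ethynyl]zinc bromide | Cn1cncc1C#C[Zn]Br
F5 | step 5 | 3-[6-bromo-1-(4-methylphenylsulfonyl)-1H-indol-3-yl]-1-(2,4-dimethoxybenzyl)-4-(1-methyl-1H-imidazol-5-yl)-1H-pyrrole-2,5-dione | Cn1cncc1C1=C(c2cn(S(=O)(=O)c3ccc(C)cc3)c3cc(Br)ccc23)C(=O)N(Cc2ccc(OC)cc2OC)C1=O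
F6 | step 5 | 3-[6-bromo-1-(4-methylphenylsulfonyl)-1H-indol-3-yl]-4-(1-methyl-1H-imidazol-5-yl)-1H-pyrrole-2,5-dione | Cn1cncc1C1=C(c2cn(S(=O)(=O)c3ccc(C)cc3)c3cc(Br)ccc23)C(=O)NC1=O
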